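The constants are those of an exercise; the run is a simulation.

At the start of the flask, X takes up Q 1.3 times as fast as Q pairs off with itself, so the yield of J turns on that race.

D 0.10 M; Q 0.150 M; X 0.15 mM; time 15 d

    X ⇌ G (K1 = 2.22, k1 = 1.24 h⁻¹)
    D.Q.X → X + J (k2 = 561 h⁻¹)
    D + Q.X → D.Q.X (k3 = 38700 L mol⁻¹ h⁻¹)
    2 Q → Q2 (k4 = 10.1 L mol⁻¹ h⁻¹)
    Q + X → Q.X (k5 = 26800 L mol⁻¹ h⁻¹)

- which holds at 15 d: what has brought the reaction to rest, or that it has not come to rest (all of D has reacted / forward and back rates have come level / it is still moving / no working catalyst is left / Q has run out first)
- how much J there is at 15 d, in percent of the D charged

- a step written with two of one species runs at k times the square of its concentration and takes two of it each time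
- the reaction counts as stopped when no species that holds the D changes by six tenths of a point or more over the second half of the time
- run time (flask): 15 d

Each Q taken into the round gives one J, and each Q that pairs off gives none. Let capture run at aQ, with a a pseudo-first-order constant, and let pairing run at bQ², with b = 20.2 L mol⁻¹ h⁻¹. Dividing one rate by the other and integrating from the charge C of Q down to zero gives the reach, R = (a/b) ln(1 + bC/a), the Q that passes through the round.

Two extreme flasks can be solved this way. In the free flask nothing queues in the round and X keeps its balance with G, holding 31.1% of the catalyst. Then a = 1.25 h⁻¹, and R is 76.1% of the D charged. In the sloped flask there is no G, and the rate is set to start at the release rate of the whole catalyst and to fall in step with Q. That sloped line is a deliberately low version, since it lies under the flat rate of a full queue, 0.0841 M h⁻¹, at every lower Q. Then a = 0.561 h⁻¹, and R is 51.6%.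

The real flask starts near the sloped one, because capture at 4020 h⁻¹ outruns release at 561 h⁻¹. It ends near the free one, because below 0.0209 M of Q capture falls behind release. This reckoning therefore commits to the midpoint, 63.8%, the mean reach. Both extremes stay below the D charged, so Q should be the limiting reagent.

The forecast says Q has run out first, with 58% of J, a lower figure than this reckoning. Its grounds are that “only once Q falls does most of what is left go through the catalytic cycle”.

The simulation gives 61.9% of J, and its ending is the forecast's: Q has run out first. At 15.0 d, 38% of the D stands stranded beside 0% of the Q. The mean reach lies 1.9 percentage points above that yield. A neighbour flask charged with 3.7 × 10⁻⁵ M of X has extremes of 36.3% and 21.4%, so its mean reach is 28.8%. That neighbour flask ends with 29.6% of J.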